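## Retrosynthetic overview

1. Ring C (the 4-chromanone ring) is cut at C2–C3 and C4–C4a: an aryl oxocarbenium ion (O1=C2, carrying ring B) and a two-carbon terminal ynamide (C3–C4) are joined in an enantioselective formal [4+2] (oxa-Povarov-type) annulation. The 4-sulfonamido-2H-chromene formed is the masked ketone.
2. Enabling feature: in ring A the ether oxygen O1 (on C8a) is para to the geranyl-bearing C6, so C4a and C8 are equivalent in an O1-aryl precursor and each is activated ortho/para by O5 and O7. C2 is benzylic to the para-methoxy ring B, which stabilises the cation, and C4 has the oxidation level of an ynamide carbon.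
3. The oxocarbenium precursor is an O-aryl O-pivaloyl acetal, made from phenol 7 and the pivaloyl chloride adduct of isovanillin acetate.
4. Phenol 7 comes from resorcinol: MOM protection, lithiation/geranylation between the two ethers, then C–H borylation/oxidation para to the geranyl group.
5. Ring order: rings A and B are bought as arenes; ring C is the only ring formed (step 7). Acid then unmasks C4=O and the three phenols.

Key step: step 7

Assumption: the sense of induction of the chiral phosphoric acid in step 7 cannot be predicted with certainty; the enantiomer of the acid is chosen so that the 2S product is formed.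

"Geranyl" below means (2E)-3,7-dimethylocta-2,6-dien-1-yl.

## Route

Step 1
Reactants: 1 resorcinol
Product: 2 1,3-bis(methoxymethoxy)benzene
Conditions: MOMCl (2.5 equiv), iPr2NEt (3 equiv), CH2Cl2, 0 °C to rt
Reagents that add atoms: chloromethyl methyl ether, COCCl
Why: Williamson-type O-alkylation of both phenols gives the bis-MOM ether, whose two acetal oxygens later direct the lithiation.

Step 2
Reactants: 2 1,3-bis(methoxymethoxy)benzene; 3 geranyl bromide
Product: 5 2-geranyl-1,3-bis(methoxymethoxy)benzene, via aryllithium 4 (not isolated)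
Conditions: n-BuLi (1.1 equiv), THF, 0 °C to rt; then CuI (copper monoiodide, 10 mol%), 3, −78 °C to rt
Reagents that add atoms: n-butyllithium, [Li]CCCC (lithium of 4 only)
Why: directed ortho-lithiation occurs at the carbon flanked by both MOM ethers, and SN2 allylation of the aryl metal with the primary allylic bromide should keep the E-alkene.

Step 3
Reactants: 5 2-geranyl-1,3-bis(methoxymethoxy)benzene
Product: 7 4-geranyl-3,5-bis(methoxymethoxy)phenol, via arylboronate 6 (not isolated)
Conditions: [Ir(OMe)(cod)]2 (1.5 mol%), 4,4′-di-tert-butyl-2,2′-bipyridine (3 mol%), B2pin2 (1.0 equiv), THF, 60 °C; then aq NaOH, 30% H2O2, 0 °C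
Reagents that add atoms: bis(pinacolato)diboron, CC1(C)OB(OC1(C)C)B1OC(C)(C)C(C)(C)O1 (boron of 6 only); hydrogen peroxide, OO (phenol oxygen of 7)
Why: sterically controlled iridium-catalysed aromatic C–H borylation should select the only ring C–H without an ortho neighbour (para to geranyl), and boronate oxidation then gives the phenol; trisubstituted alkenes and MOM ethers should tolerate both stages.

Step 4
Reactants: 8 isovanillin
Product: 9 5-formyl-2-methoxyphenyl acetate
Conditions: Ac2O, pyridine, DMAP (cat.), CH2Cl2, rt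
Reagents that add atoms: acetic anhydride, CC(=O)OC(C)=O
Why: O-acetylation protects the ring B phenol with a group that is inert to acyl chlorides and is removed by acid methanolysis at the end.

Step 5
Reactants: 9 5-formyl-2-methoxyphenyl acetate
Product: 10 (3-acetoxy-4-methoxyphenyl)(chloro)methyl pivalate (racemic)
Conditions: pivaloyl chloride (1.2 equiv), ZnCl2 (2 mol%), CH2Cl2, 0 °C to rt; concentrated and used crude
Reagents that add atoms: pivaloyl chloride, CC(C)(C)C(Cl)=O
Why: ZnCl2-catalysed addition of an acyl chloride across the aldehyde C=O (α-chloroalkyl ester formation) is an established reaction; the racemic acetal carbon is planarised again in step 7.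

Step 6
Reactants: 7 4-geranyl-3,5-bis(methoxymethoxy)phenol; 10 (3-acetoxy-4-methoxyphenyl)(chloro)methyl pivalate
Product: 11 (3-acetoxy-4-methoxyphenyl)[4-geranyl-3,5-bis(methoxymethoxy)phenoxy]methyl pivalate (racemic)
Conditions: iPr2NEt (2 equiv), CH2Cl2, −20 to 0 °C; rapid chromatography on Et3N-deactivated silica
Reagents that add atoms: none
Why: O-alkylation of the phenol by the readily ionised α-chloro ester under amine-base conditions (as in acyloxymethyl aryl ether formation) should give the mixed acetal without acyl transfer from the aryl acetate.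

Step 7
Reactants: 11 (3-acetoxy-4-methoxyphenyl)[4-geranyl-3,5-bis(methoxymethoxy)phenoxy]methyl pivalate; 12 N-ethynyl-N,4-dimethylbenzenesulfonamide
Product: 15 N-[(2S)-2-(3-acetoxy-4-methoxyphenyl)-6-geranyl-5,7-bis(methoxymethoxy)-2H-chromen-4-yl]-N,4-dimethylbenzenesulfonamide, via oxocarbenium ion 13 (not isolated), via keteniminium ion 14 (not isolated)
Conditions: 3,3′-bis(2,4,6-triisopropylphenyl)-1,1′-binaphthyl-2,2′-diyl hydrogen phosphate (C50H57O4P, 10 mol%, the enantiomer that gives 2S), 12 (2 equiv), 4 Å molecular sieves, toluene, −40 to −20 °C; Et3N quench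
Reagents that add atoms: none
Why: Proposed new method: the chiral phosphoric acid protonates the pivalate of 11 and releases aryl oxocarbenium ion 13 as a contact ion pair with the chiral phosphate; the nucleophilic terminal carbon of ynamide 12 adds to the oxocarbenium carbon (future C2–C3) to give keteniminium ion 14, whose digonal carbon is captured by the ring A carbon ortho to the ether oxygen (future C4–C4a), and loss of a proton returns the acid. The closest known reactions are the oxa-Povarov reaction of aryl oxocarbenium ions with alkenes, formal [4+2] annulations of N-aryl imines with ynamides, chiral-phosphate-controlled Povarov reactions and the Friedel–Crafts capture of keteniminium ions by arenes. Ring C closes by a 6-exo-dig Friedel–Crafts alkenylation (the C=N+ bond stays outside the ring and C3=C4 ends up inside it). The only new stereocentre, C2, is set in the first bond formation, where the chiral phosphate counter-ion should shield one face of the planar oxocarbenium ion. The step needs ionisation by loss of pivalate and not of the aryloxide (the acyloxy group is the better leaving group and cannot stabilise a cation), attack through the ynamide β-carbon (secured by nitrogen polarisation), and a single closure site (the two carbons ortho to the ether oxygen are equivalent and each is activated ortho and para by the MOM ethers, with geranyl para to that oxygen). The geranyl alkenes and the ring B carbons ortho to C2 (meta to the methoxy group) are far weaker nucleophiles than the ynamide and ring A.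

Step 8
Reactants: 15 N-[(2S)-2-(3-acetoxy-4-methoxyphenyl)-6-geranyl-5,7-bis(methoxymethoxy)-2H-chromen-4-yl]-N,4-dimethylbenzenesulfonamide
Product: 16 (2S)-6-geranyl-5,7-dihydroxy-2-(3-hydroxy-4-methoxyphenyl)-2,3-dihydro-4H-chromen-4-one
Conditions: 3 M aq HCl, MeOH/THF, 40 °C
Reagents that add atoms: water, O
Why: C3 protonation of the electron-rich enesulfonamide, addition of water and loss of the sulfonamide (enamide hydrolysis) should reveal the C4 ketone, while the same acid cleaves both MOM acetals and methanolyses the aryl acetate; C2 is not involved, so the 2S configuration should be kept.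

## Compound list

1 | resorcinol (benzene-1,3-diol) | Oc1cccc(O)c1 | starting material
2 | 1,3-bis(methoxymethoxy)benzene | COCOc1cccc(OCOC)c1 | intermediate
3 | geranyl bromide, (2E)-1-bromo-3,7-dimethylocta-2,6-diene | BrC/C=C(\C)CCC=C(C)C | starting material
4 | [2,6-bis(methoxymethoxy)phenyl]lithium | [Li]c1c(OCOC)cccc1OCOC | intermediate
5 | 2-[(2E)-3,7-dimethylocta-2,6-dien-1-yl]-1,3-bis(methoxymethoxy)benzene | COCOc1cccc(OCOC)c1C/C=C(\C)CCC=C(C)C | intermediate
6 | 2-[4-geranyl-3,5-bis(methoxymethoxy)phenyl]-4,4,5,5-tetramethyl-1,3,2-dioxaborolane | COCOc1cc(B2OC(C)(C)C(C)(C)O2)cc(OCOC)c1C/C=C(\C)CCC=C(C)C | intermediate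
7 | 4-[(2E)-3,7-dimethylocta-2,6-dien-1-yl]-3,5-bis(methoxymethoxy)phenol | COCOc1cc(O)cc(OCOC)c1C/C=C(\C)CCC=C(C)C | intermediate
8 | isovanillin (3-hydroxy-4-methoxybenzaldehyde) | COc1ccc(C=O)cc1O | starting material
9 | 5-formyl-2-methoxyphenyl acetate | COc1ccc(C=O)cc1OC(C)=O | intermediate
10 | (3-acetoxy-4-methoxyphenyl)(chloro)methyl 2,2-dimethylpropanoate, racemic | COc1ccc(C(Cl)OC(=O)C(C)(C)C)cc1OC(C)=O | intermediate
11 | (3-acetoxy-4-methoxyphenyl)[4-geranyl-3,5-bis(methoxymethoxy)phenoxy]methyl 2,2-dimethylpropanoate, racemic | COc1ccc(C(Oc2cc(OCOC)c(C/C=C(\C)CCC=C(C)C)c(OCOC)c2)OC(=O)C(C)(C)C)cc1OC(C)=O | intermediate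
12 | N-ethynyl-N,4-dimethylbenzenesulfonamide | C#CN(C)S(=O)(=O)c1ccc(C)cc1 | starting material
13 | [(3-acetoxy-4-methoxyphenyl)methylidene][4-geranyl-3,5-bis(methoxymethoxy)phenyl]oxonium, paired with the chiral phosphate | COc1ccc(C=[O+]c2cc(OCOC)c(C/C=C(\C)CCC=C(C)C)c(OCOC)c2)cc1OC(C)=O | intermediate
14 | N-{(3S)-3-(3-acetoxy-4-methoxyphenyl)-3-[4-geranyl-3,5-bis(methoxymethoxy)phenoxy]prop-1-en-1-ylidene}-N-methyl-4-methylbenzenesulfonamidium (keteniminium ion) | COc1ccc([C@@H](Oc2cc(OCOC)c(C/C=C(\C)CCC=C(C)C)c(OCOC)c2)C=C=[N+](C)S(=O)(=O)c2ccc(C)cc2)cc1OC(C)=O | intermediate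
15 | N-[(2S)-2-(3-acetoxy-4-methoxyphenyl)-6-geranyl-5,7-bis(methoxymethoxy)-2H-chromen-4-yl]-N,4-dimethylbenzenesulfonamide | COc1ccc([C@@H]2C=C(N(C)S(=O)(=O)c3ccc(C)cc3)c3c(cc(OCOC)c(C/C=C(\C)CCC=C(C)C)c3OCOC)O2)cc1OC(C)=O | intermediate
16 | (2S)-6-[(2E)-3,7-dimethylocta-2,6-dien-1-yl]-5,7-dihydroxy-2-(3-hydroxy-4-methoxyphenyl)-2,3-dihydro-4H-chromen-4-one | COc1ccc([C@@H]2CC(=O)c3c(cc(O)c(C/C=C(\C)CCC=C(C)C)c3O)O2)cc1O | target

## Summary

Total step count: 8.
Longest linear sequence: 6 steps (steps 1, 2, 3, 6, 7, 8, from resorcinol); the ring B branch (steps 4 and 5) joins at step 6.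

Steps most likely to fail:

**Step 7 (proposed new method).** Possible failures are poor facial discrimination in the oxocarbenium–phosphate ion pair, consumption of the ynamide by direct protonation, and capture of the keteniminium ion by pivalate or phosphate instead of by ring A. The fallback uses known chemistry, sets out from 11 and comes back at 16: the two bonds are made one after the other and the enantiomers are separated by kinetic resolution. Mukaiyama-type addition of 1,1-bis(trimethylsilyloxy)ethene to 11 (TMSOTf cat., CH2Cl2, −78 °C) should give trimethylsilyl 3-(3-acetoxy-4-methoxyphenyl)-3-(aryloxy)propanoate F1, hydrolysed on work-up to the racemic acid F2. Intramolecular Friedel–Crafts acylation (trifluoroacetic anhydride, CH2Cl2, 0 °C) should close ring C to the racemic protected flavanone F3. Asymmetric transfer hydrogenation with RuCl(p-cymene)[(R,R)-TsDPEN] and HCO2H/Et3N, stopped near half conversion, should reduce the 2R ketone to the cis-flavan-4-ol F5 and leave the (2S)-flavanone F4, which the conditions of step 8 should convert into 16.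

**Step 6.** Possible failures are C-alkylation of the very electron-rich phenol instead of O-alkylation, reversal of the acyl chloride addition of step 5, and hydrolysis of the mixed acetal during isolation. The fallback sets out from 7 and 9 and comes back at oxocarbenium ion 13 within step 7, using a benzotriazole N,O-acetal as the ion precursor. Aldehyde 9 and 1H-benzotriazole should give the hemiaminal F6, which thionyl chloride converts into the 1-(α-chlorobenzyl)benzotriazole F7. Phenol 7 (K2CO3, MeCN, 0 °C) should displace chloride to give the crystalline N-(α-aryloxybenzyl)benzotriazole F8, which loses benzotriazole under the acid of step 7 to give 13.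

**Step 8.** Possible failures are sluggish hydrolysis of the enesulfonamide, acid-promoted cyclisation of the geranyl chain onto the flanking phenols, and erosion of enantiopurity by reversible opening of ring C under prolonged acid. The fallback sets out from 15 and comes back at 16, unmasking stepwise so that the ketone is revealed last under very mild acid. The acetate is removed at the chromene stage (K2CO3, MeOH, 0 °C) to give phenol F9. The two MOM ethers are cleaved non-hydrolytically (TMSOTf, 2,2′-bipyridyl, CH2Cl2, 0 °C, then water) to give the triol enesulfonamide F10, which dilute aqueous oxalic acid in THF at rt should hydrolyse to 16.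

## Further compounds

F1 | step 7 | trimethylsilyl 3-(3-acetoxy-4-methoxyphenyl)-3-[4-geranyl-3,5-bis(methoxymethoxy)phenoxy]propanoate, racemic | C[Si](C)(C)OC(=O)CC(Oc1cc(OCOC)c(C/C=C(\C)CCC=C(C)C)c(OCOC)c1)c1ccc(OC)c(OC(C)=O)c1
F2 | step 7 | 3-(3-acetoxy-4-methoxyphenyl)-3-[4-geranyl-3,5-bis(methoxymethoxy)phenoxy]propanoic acid, racemic | OC(=O)CC(Oc1cc(OCOC)c(C/C=C(\C)CCC=C(C)C)c(OCOC)c1)c1ccc(OC)c(OC(C)=O)c1
F3 | step 7 | 2-(3-acetoxy-4-methoxyphenyl)-6-geranyl-5,7-bis(methoxymethoxy)-2,3-dihydro-4H-chromen-4-one, racemic | COc1ccc(C2CC(=O)c3c(cc(OCOC)c(C/C=C(\C)CCC=C(C)C)c3OCOC)O2)cc1OC(C)=O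
F4 | step 7 | (2S)-2-(3-acetoxy-4-methoxyphenyl)-6-geranyl-5,7-bis(methoxymethoxy)-2,3-dihydro-4H-chromen-4-one | COc1ccc([C@@H]2CC(=O)c3c(cc(OCOC)c(C/C=C(\C)CCC=C(C)C)c3OCOC)O2)cc1OC(C)=O
F5 | step 7 | (2R,4R)-2-(3-acetoxy-4-methoxyphenyl)-6-geranyl-5,7-bis(methoxymethoxy)-3,4-dihydro-2H-chromen-4-ol (cis) | COc1ccc([C@H]2C[C@@H](O)c3c(cc(OCOC)c(C/C=C(\C)CCC=C(C)C)c3OCOC)O2)cc1OC(C)=O
F6 | step 6 | 5-[(1H-benzotriazol-1-yl)(hydroxy)methyl]-2-methoxyphenyl acetate, racemic | COc1ccc(C(O)n2nnc3ccccc32)cc1OC(C)=O
F7 | step 6 | 5-[(1H-benzotriazol-1-yl)(chloro)methyl]-2-methoxyphenyl acetate, racemic | COc1ccc(C(Cl)n2nnc3ccccc32)cc1OC(C)=O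
F8 | step 6 | 5-{(1H-benzotriazol-1-yl)[4-geranyl-3,5-bis(methoxymethoxy)phenoxy]methyl}-2-methoxyphenyl acetate, racemic | COc1ccc(C(Oc2cc(OCOC)c(C/C=C(\C)CCC=C(C)C)c(OCOC)c2)n2nnc3ccccc32)cc1OC(C)=O
F9 | step 8 | N-[(2S)-6-geranyl-2-(3-hydroxy-4-methoxyphenyl)-5,7-bis(methoxymethoxy)-2H-chromen-4-yl]-N,4-dimethylbenzenesulfonamide | COc1ccc([C@@H]2C=C(N(C)S(=O)(=O)c3ccc(C)cc3)c3c(cc(OCOC)c(C/C=C(\C)CCC=C(C)C)c3OCOC)O2)cc1O
F10 | step 8 | N-[(2S)-6-geranyl-5,7-dihydroxy-2-(3-hydroxy-4-methoxyphenyl)-2H-chromen-4-yl]-N,4-dimethylbenzenesulfonamide | COc1ccc([C@@H]2C=C(N(C)S(=O)(=O)c3ccc(C)cc3)c3c(cc(O)c(C/C=C(\C)CCC=C(C)C)c3O)O2)cc1O
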